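All constants belong to no real substance.

Take the ratio of two captures. Electrophile and nucleophile couple to product and set acid free, and that acid binds at balance either to the nucleophile or to the free base. Divide one capture by the other and the acid concentration drops out. Reckoned from the charges, the electrophile concentration goes too, since both charges are in equivalents, but in the flask the ratio follows free nucleophile and free base as they change.

electrophile 0.20 M (fed, over 4.0 min); nucleophile 1.05 equiv; free base 3.00 equiv; time 1.0 h; the fed solution adds 0.25 times the starting volume

1. the state of affairs at 1.0 h: stopped, and by what, or still going (it is still moving / all of the electrophile has reacted / the free base has run out first / the nucleophile has run out first)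
2. amount of product at 1.0 h, in percent of the electrophile charged

- every charge counts on the volume at the start, and the solution that is fed holds the whole dose
- the reaction counts as stopped when no species that holds the electrophile changes by six tenths of a point or more over the second half of the time
- run time (flask): 1.0 h

Reckon from the charges:

capture ratio = 3990 L mol⁻¹ × 1.05 equiv / (640 L mol⁻¹ × 3.00 equiv) = 2.18

Call this the starting capture ratio, acid bound by nucleophile over acid bound by free base. While the ratio stands at that value, each product costs its own nucleophile plus the bound share:

free nucleophile spent per product = 1 + ratio / (1 + ratio) = 1.69

Turn the question round. For the electrophile, the limiting reagent by charge, to react to the end, free nucleophile must last, and that asks a cost no higher than 1.05. This flask starts at 1.69, so at that cost the charge covers 0.623 equiv of electrophile. Beyond that mark, coupling lives on what a falling ratio releases. Commit to a flask still moving at 1.0 h, with product above the mark; this mark is an estimate, not a yield.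

The forecast says it is still moving, with 83 % of product, on the view that “the free nucleophile collapses as acid builds up”.

The simulation gives it is still moving, with 83.0 % of product and 9.9 percentage points of change over the second half.

    electrophile + nucleophile → acid set free + product (k1 = 0.961 L mol⁻¹ min⁻¹)
    nucleophile + acid set free ⇌ protonated nucleophile, settled at all times (K2 = 3990 L mol⁻¹)
    acid set free + free base ⇌ salt of the base, settled at all times (K3 = 640 L mol⁻¹)
    acid set free → by-product carried off (k4 = 0.0249 min⁻¹)

At the end of the feed this flask had spent 1.59 equiv of nucleophile per equivalent of product, and by 1.00 h its capture ratio reads 0.209. Strike the binding to the free base and product drops from 83.0 % to 56.8 %, the largest single effect; the reckoned cost is then 2, a mark of 0.525 equiv.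

The neighbour charged with 0.34 M of electrophile starts from the same ratio, 2.18, so its free nucleophile should follow this flask's path against product. It gives 88.5 % of product with 5.0 % of nucleophile, between this flask's 83.0 % with 7.39 % and its 98.5 % with 1.73 % at 10.0 h.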